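1. The target is a trans-fused daucane: cyclopentane ring A (C1–C5, daucane numbers) shares the C1–C5 bond with cycloheptene ring B (C1, C5, C6–C10). The enabling feature is that carbinol carbon C9 of ring B is bonded to C8 of the endocyclic Z-trisubstituted C7=C8(CH3) olefin, whose other end carries carbinol C6, while C6 and C10 sit trans on C5/C1 of ring A. C8–C9 is therefore an alkenyl iodide + aldehyde retron, and an intramolecular Nozaki–Hiyama–Kishi coupling closes ring B last, sets C9 and leaves C9–OH as the only acylable hydroxyl.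
2. The precursor of the key step is ring A carrying CH2CHO on C1 and a (Z)-3-iodobut-2-enyl 4-silyloxybenzoate on C5. The C–I bond is held cis to C6 by hydroxyl-directed trans-hydroalumination/iodination of a propargylic alcohol.
3. C5–C6, with the C5 and C6 stereocentres, comes from an anti boron aldol of a regiodefined cyclopentanone enolate with but-2-ynal (linchpin for C6, C7, C8 and the C8 methyl). C4 comes from isopropyl addition to the ring ketone.
4. Quaternary C1 comes from a copper-catalysed asymmetric conjugate addition of Me3Al to 3-(1,3-dioxolan-2-ylmethyl)cyclopent-2-enone, itself a Stork–Danheiser product of 3-ethoxycyclopent-2-enone.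
5. Ring order: ring A is bought as the cyclopentenone and elaborated in steps 1–8; ring B is closed in step 9; acetylation and desilylation finish the route.

Key step: step 9

Remarks (assumptions on the chemistry)
- Atom numbers C1–C10 are daucane numbers: C1 quaternary ring-fusion carbon with CH3, C4 carbinol carbon with isopropyl, C5 ring-fusion CH, C6 aroyloxy carbon, C7=C8 olefin (CH3 on C8), C9 acetoxy carbon, C10 CH2.
- The sense of induction of the copper/phosphoramidite catalyst in step 2 is assumed to be selectable through the ligand enantiomer; the enantiomer that gives the (R) quaternary carbon is used.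
- The CIP label of C6 changes from R (acyclic alkyne and iodide series) to S (after ring closure) only through a priority change; the geometry stays the same.

Step 1
Reactants: 1 3-ethoxycyclopent-2-en-1-one; 2 (1,3-dioxolan-2-ylmethyl)magnesium bromide
Product: 4 3-(1,3-dioxolan-2-ylmethyl)cyclopent-2-en-1-one, via bromomagnesium carbinolate 3 (not isolated)
Conditions: THF, 0 °C → rt; then 1 M aq. HCl, 0 °C, short contact
Reagents that add atoms: water O
Why: Stork–Danheiser enone transposition, in which 1,2-addition of the Grignard reagent to the vinylogous ester and acid-promoted hydrolysis/elimination of the enol-ether carbinol should give the 3-substituted enone carrying C10 and masked C9, with no stereocentre formed and the dioxolane surviving the brief cold acid.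

Step 2
Reactants: 4 3-(1,3-dioxolan-2-ylmethyl)cyclopent-2-en-1-one
Product: 6 {[(3R)-3-(1,3-dioxolan-2-ylmethyl)-3-methylcyclopent-1-en-1-yl]oxy}trimethylsilane, via dimethylaluminium enolate 5 (not isolated)
Conditions: Me3Al, CuTC [Cu(O2CC4H3S)] (5 mol%), chiral biphenol-derived phosphoramidite ligand (10 mol%), Et2O, −30 °C; then TMSOTf, −30 → 0 °C
Reagents that add atoms: trimethylaluminium C[Al](C)C; trimethylsilyl trifluoromethanesulfonate C[Si](C)(C)OS(=O)(=O)C(F)(F)F
Why: Copper-catalysed asymmetric conjugate addition of a trialkylaluminium to a β-substituted cyclopentenone should create the quaternary C1 centre, its (R) configuration fixed by the ligand enantiomer, and O-silylation of the aluminium enolate locks the enolate regiochemistry at C4–C5.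

Step 3
Reactants: 7 but-2-yn-1-ol
Product: 8 but-2-ynal
Conditions: MnO2, CH2Cl2, rt; used as a solution
Reagents that add atoms: none
Why: Chemoselective MnO2 oxidation of a propargylic alcohol should give the ynal without over-oxidation; no stereocentre is involved.

Step 4
Reactants: 6 {[(3R)-3-(1,3-dioxolan-2-ylmethyl)-3-methylcyclopent-1-en-1-yl]oxy}trimethylsilane; 8 but-2-ynal
Product: 11 (2S,3R)-3-(1,3-dioxolan-2-ylmethyl)-2-[(1R)-1-hydroxybut-2-yn-1-yl]-3-methylcyclopentan-1-one, via lithium enolate 9 (not isolated), via dibutylboron enolate 10 (not isolated)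
Conditions: MeLi, THF, 0 °C; Bu2BOTf, −78 °C; then the aldehyde, −78 → −20 °C; H2O2, pH 7 buffer, MeOH, 0 °C
Reagents that add atoms: none
Why: Regiospecific enolate release, Li→B exchange and a Zimmerman–Traxler boron aldol addition should give the anti aldol from the E(O) cyclic enolate (sets C6 relative to C5), the aldehyde approaching the enolate face anti to the bulkier CH2-dioxolanyl arm on C1, so that C6 ends up cis to the C1 methyl (sets C5, the future trans ring fusion).

Step 5
Reactants: 11 (2S,3R)-3-(1,3-dioxolan-2-ylmethyl)-2-[(1R)-1-hydroxybut-2-yn-1-yl]-3-methylcyclopentan-1-one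
Product: 12 (1R,2S,3R)-3-(1,3-dioxolan-2-ylmethyl)-2-[(1R)-1-hydroxybut-2-yn-1-yl]-3-methyl-1-(propan-2-yl)cyclopentan-1-ol
Conditions: i-PrMgCl (excess), LaCl3·2LiCl, THF, −20 → 0 °C; then H2O
Reagents that add atoms: isopropylmagnesium chloride CC(C)[Mg]Cl
Why: Lanthanide-assisted Grignard 1,2-addition to a hindered, enolisable ketone should deliver isopropyl to the ring face anti to the adjacent C5 side chain (the open face of the C6–O/C4=O chelate), giving the tertiary C4 alcohol with OH cis to C6.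

Step 6
Reactants: 12 (1R,2S,3R)-3-(1,3-dioxolan-2-ylmethyl)-2-[(1R)-1-hydroxybut-2-yn-1-yl]-3-methyl-1-(propan-2-yl)cyclopentan-1-ol
Product: 14 (1R,2S,3R)-3-(1,3-dioxolan-2-ylmethyl)-2-[(1R,2Z)-1-hydroxy-3-iodobut-2-en-1-yl]-3-methyl-1-(propan-2-yl)cyclopentan-1-ol, via cyclic alkenylalanate 13 (not isolated)
Conditions: NaAlH2(OCH2CH2OCH3)2 (Red-Al, excess), THF, 0 °C → rt; then I2, −78 → 0 °C
Reagents that add atoms: iodine II
Why: Hydroxyl-directed trans-hydroalumination of the propargylic alcohol (hydride to C7, aluminium to C8 inside a five-membered oxa-alumina ring) followed by iodinolysis with retention should give the (Z)-γ-iodoallylic alcohol with iodine cis to C6; no new stereocentre is formed.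

Step 7
Reactants: 14 (1R,2S,3R)-3-(1,3-dioxolan-2-ylmethyl)-2-[(1R,2Z)-1-hydroxy-3-iodobut-2-en-1-yl]-3-methyl-1-(propan-2-yl)cyclopentan-1-ol; 15 4-{[tert-butyl(dimethyl)silyl]oxy}benzoic acid
Product: 16 (1R,2Z)-1-[(1S,2R,5R)-2-(1,3-dioxolan-2-ylmethyl)-5-hydroxy-2-methyl-5-(propan-2-yl)cyclopentyl]-3-iodobut-2-en-1-yl 4-{[tert-butyl(dimethyl)silyl]oxy}benzoate
Conditions: DCC, DMAP (cat.), CH2Cl2, rt
Reagents that add atoms: none
Why: Steglich esterification should acylate the secondary allylic C6 hydroxyl with retention, while the tertiary C4 hydroxyl is too hindered to react.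

Step 8
Reactants: 16 (1R,2Z)-1-[(1S,2R,5R)-2-(1,3-dioxolan-2-ylmethyl)-5-hydroxy-2-methyl-5-(propan-2-yl)cyclopentyl]-3-iodobut-2-en-1-yl 4-{[tert-butyl(dimethyl)silyl]oxy}benzoate
Product: 17 (1R,2Z)-1-[(1S,2R,5R)-2-hydroxy-5-methyl-5-(2-oxoethyl)-2-(propan-2-yl)cyclopentyl]-3-iodobut-2-en-1-yl 4-{[tert-butyl(dimethyl)silyl]oxy}benzoate
Conditions: TsOH·H2O (cat.), acetone/H2O, rt
Reagents that add atoms: water O
Why: Acid-catalysed acetal hydrolysis should free the C9 aldehyde while the aryl silyl ether, allylic ester and tertiary alcohol tolerate the mild acid, and the trans relation of C4–OH and the C1 arm rules out lactol formation.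

Step 9
Reactants: 17 (1R,2Z)-1-[(1S,2R,5R)-2-hydroxy-5-methyl-5-(2-oxoethyl)-2-(propan-2-yl)cyclopentyl]-3-iodobut-2-en-1-yl 4-{[tert-butyl(dimethyl)silyl]oxy}benzoate
Product: 19 (3R,3aS,4S,7S,8aR)-3,7-dihydroxy-6,8a-dimethyl-3-(propan-2-yl)-1,2,3,3a,4,7,8,8a-octahydroazulen-4-yl 4-{[tert-butyl(dimethyl)silyl]oxy}benzoate, via alkenylchromium dichloride 18 (not isolated)
Conditions: CrCl2 (excess), NiCl2 (cat.), degassed DMSO/THF, rt, slow addition of the substrate (high dilution); then H2O
Reagents that add atoms: none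
Why: Zerovalent nickel, formed in the flask from NiCl2 by divalent chromium, should insert into the C8–I bond with retention of the Z geometry and pass the alkenyl group to trivalent chromium, and alkenylchromium 18 then adds intramolecularly to the C9 aldehyde to give the cycloheptenol after hydrolysis of the chromium alkoxide. The closest known reaction type is the Nozaki–Hiyama–Kishi cyclisation of iodoalkenyl aldehydes used for medium and large carbocycles. Ring B (C1, C5, C6, C7, C8, C9, C10) is closed by C8–C9 bond formation as a 7-exo-trig addition to the carbonyl with the C7=C8 olefin endocyclic, which is geometrically possible only because step 6 placed the C–I bond cis to C6. The new stereocentre C9 is substrate-controlled: in the ring-forming transition state the bulky chromium-bound carbonyl oxygen should turn away from the angular C1 methyl on the β face and from the C8 methyl (allylic 1,2-strain), so that the C9–O bond develops on the α face, cis to the C6 ester (9S). The step needs chemoselectivity for the aldehyde over the benzoate carbonyl and tolerance of the free tertiary alcohol and the aryl silyl ether, which the mild, non-basic alkenylchromium reagent secures. It also needs cyclisation to outrun oligomerisation, which high dilution and the trans C1/C5 substitution of ring A secure.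

Step 10
Reactants: 19 (3R,3aS,4S,7S,8aR)-3,7-dihydroxy-6,8a-dimethyl-3-(propan-2-yl)-1,2,3,3a,4,7,8,8a-octahydroazulen-4-yl 4-{[tert-butyl(dimethyl)silyl]oxy}benzoate
Product: 20 (3R,3aS,4S,7S,8aR)-7-(acetyloxy)-3-hydroxy-6,8a-dimethyl-3-(propan-2-yl)-1,2,3,3a,4,7,8,8a-octahydroazulen-4-yl 4-{[tert-butyl(dimethyl)silyl]oxy}benzoate
Conditions: Ac2O, pyridine, DMAP (cat.), CH2Cl2, 0 °C → rt
Reagents that add atoms: acetic anhydride CC(=O)OC(C)=O
Why: DMAP-catalysed acetylation should esterify the only secondary hydroxyl (C9) with retention, the tertiary C4 hydroxyl being unreactive under these conditions.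

Step 11
Reactants: 20 (3R,3aS,4S,7S,8aR)-7-(acetyloxy)-3-hydroxy-6,8a-dimethyl-3-(propan-2-yl)-1,2,3,3a,4,7,8,8a-octahydroazulen-4-yl 4-{[tert-butyl(dimethyl)silyl]oxy}benzoate
Product: 21 (3R,3aS,4S,7S,8aR)-7-(acetyloxy)-3-hydroxy-6,8a-dimethyl-3-(propan-2-yl)-1,2,3,3a,4,7,8,8a-octahydroazulen-4-yl 4-hydroxybenzoate (CNP0305796.2)
Conditions: Bu4NF, AcOH, THF, 0 °C
Reagents that add atoms: none
Why: Fluoride-mediated cleavage of the aryl silyl ether, buffered with acetic acid so that neither ester migrates or hydrolyses, should release the phenol and give the target.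

Compound list
1 | 3-ethoxycyclopent-2-en-1-one | CCOC1=CC(=O)CC1 | starting material
2 | (1,3-dioxolan-2-ylmethyl)magnesium bromide | Br[Mg]CC1OCCO1 | starting material
3 | bromomagnesium 1-(1,3-dioxolan-2-ylmethyl)-3-ethoxycyclopent-2-en-1-olate (formed in the flask) | CCOC1=CC(CC2OCCO2)(O[Mg]Br)CC1 | intermediate
4 | 3-(1,3-dioxolan-2-ylmethyl)cyclopent-2-en-1-one | O=C1C=C(CC2OCCO2)CC1 | intermediate
5 | dimethylaluminium (3R)-3-(1,3-dioxolan-2-ylmethyl)-3-methylcyclopent-1-en-1-olate (formed in the flask) | C[Al](C)OC1=C[C@@](C)(CC2OCCO2)CC1 | intermediate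
6 | {[(3R)-3-(1,3-dioxolan-2-ylmethyl)-3-methylcyclopent-1-en-1-yl]oxy}trimethylsilane | C[Si](C)(C)OC1=C[C@@](C)(CC2OCCO2)CC1 | intermediate
7 | but-2-yn-1-ol | CC#CCO | starting material
8 | but-2-ynal | CC#CC=O | intermediate
9 | lithium (3R)-3-(1,3-dioxolan-2-ylmethyl)-3-methylcyclopent-1-en-1-olate (formed in the flask) | [Li]OC1=C[C@@](C)(CC2OCCO2)CC1 | intermediate
10 | dibutyl{[(3R)-3-(1,3-dioxolan-2-ylmethyl)-3-methylcyclopent-1-en-1-yl]oxy}borane (formed in the flask) | CCCCB(CCCC)OC1=C[C@@](C)(CC2OCCO2)CC1 | intermediate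
11 | (2S,3R)-3-(1,3-dioxolan-2-ylmethyl)-2-[(1R)-1-hydroxybut-2-yn-1-yl]-3-methylcyclopentan-1-one | O1CCOC1C[C@@]2(C)CCC(=O)[C@@H]2[C@@H](O)C#CC | intermediate
12 | (1R,2S,3R)-3-(1,3-dioxolan-2-ylmethyl)-2-[(1R)-1-hydroxybut-2-yn-1-yl]-3-methyl-1-(propan-2-yl)cyclopentan-1-ol | O1CCOC1C[C@@]2(C)CC[C@@](O)(C(C)C)[C@@H]2[C@@H](O)C#CC | intermediate
13 | sodium cyclic (Z)-alkenylalanate of 12: 2,2-bis(2-methoxyethoxy)-1,2-oxaaluminol-2-uide ring across O6 and C8 (formed in the flask) | [Na+].O1CCOC1C[C@@]2(C)CC[C@@](O)(C(C)C)[C@@H]2[C@@H](O[Al-]3(OCCOC)OCCOC)C=C3C | intermediate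
14 | (1R,2S,3R)-3-(1,3-dioxolan-2-ylmethyl)-2-[(1R,2Z)-1-hydroxy-3-iodobut-2-en-1-yl]-3-methyl-1-(propan-2-yl)cyclopentan-1-ol | O1CCOC1C[C@@]2(C)CC[C@@](O)(C(C)C)[C@@H]2[C@@H](O)/C=C(/C)I | intermediate
15 | 4-{[tert-butyl(dimethyl)silyl]oxy}benzoic acid | CC(C)(C)[Si](C)(C)Oc1ccc(cc1)C(O)=O | starting material
16 | (1R,2Z)-1-[(1S,2R,5R)-2-(1,3-dioxolan-2-ylmethyl)-5-hydroxy-2-methyl-5-(propan-2-yl)cyclopentyl]-3-iodobut-2-en-1-yl 4-{[tert-butyl(dimethyl)silyl]oxy}benzoate | O1CCOC1C[C@@]2(C)CC[C@@](O)(C(C)C)[C@@H]2[C@@H](OC(=O)c3ccc(O[Si](C)(C)C(C)(C)C)cc3)/C=C(/C)I | intermediate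
17 | (1R,2Z)-1-[(1S,2R,5R)-2-hydroxy-5-methyl-5-(2-oxoethyl)-2-(propan-2-yl)cyclopentyl]-3-iodobut-2-en-1-yl 4-{[tert-butyl(dimethyl)silyl]oxy}benzoate | O=CC[C@@]1(C)CC[C@@](O)(C(C)C)[C@@H]1[C@@H](OC(=O)c2ccc(O[Si](C)(C)C(C)(C)C)cc2)/C=C(/C)I | intermediate
18 | (Z)-alkenylchromium dichloride from 17, CrCl2 on C8 in place of iodine (formed in the flask) | O=CC[C@@]1(C)CC[C@@](O)(C(C)C)[C@@H]1[C@@H](OC(=O)c2ccc(O[Si](C)(C)C(C)(C)C)cc2)/C=C(/C)[Cr](Cl)Cl | intermediate
19 | (3R,3aS,4S,7S,8aR)-3,7-dihydroxy-6,8a-dimethyl-3-(propan-2-yl)-1,2,3,3a,4,7,8,8a-octahydroazulen-4-yl 4-{[tert-butyl(dimethyl)silyl]oxy}benzoate | O[C@H]1C[C@@]2(C)CC[C@@](O)(C(C)C)[C@@H]2[C@@H](OC(=O)c3ccc(O[Si](C)(C)C(C)(C)C)cc3)C=C1C | intermediate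
20 | (3R,3aS,4S,7S,8aR)-7-(acetyloxy)-3-hydroxy-6,8a-dimethyl-3-(propan-2-yl)-1,2,3,3a,4,7,8,8a-octahydroazulen-4-yl 4-{[tert-butyl(dimethyl)silyl]oxy}benzoate | CC(=O)O[C@H]1C[C@@]2(C)CC[C@@](O)(C(C)C)[C@@H]2[C@@H](OC(=O)c3ccc(O[Si](C)(C)C(C)(C)C)cc3)C=C1C | intermediate
21 | (3R,3aS,4S,7S,8aR)-7-(acetyloxy)-3-hydroxy-6,8a-dimethyl-3-(propan-2-yl)-1,2,3,3a,4,7,8,8a-octahydroazulen-4-yl 4-hydroxybenzoate | CC(=O)O[C@H]1C[C@@]2(C)CC[C@@](O)(C(C)C)[C@@H]2[C@@H](OC(=O)c2ccc(O)cc2)C=C1C | target

Total step count: 11. Longest linear sequence: 10 (steps 1, 2, 4–11; step 3 prepares aldehyde 8).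

Steps most likely to fail

Step 9. The alkenylchromium may attack the undesired face of the C9 aldehyde during ring closure, so that the 9-epimer forms alongside or instead of 19. The fallback sets out from 17 and comes back at 20. The cyclisation is run unchanged and the epimers are separated. The epimer (3R,3aS,4S,7R,8aR)-3,7-dihydroxy-6,8a-dimethyl-3-(propan-2-yl)-1,2,3,3a,4,7,8,8a-octahydroazulen-4-yl 4-{[tert-butyl(dimethyl)silyl]oxy}benzoate F1 is then esterified with acetic acid under Mitsunobu conditions (PPh3, DIAD, THF). This should install the acetate with SN2 inversion at C9 and give 20 directly, so that both epimers converge: 19 through step 10, F1 through invertive acetylation.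

Step 4. Part of the aldol may leak through an open transition state if Li→B exchange is incomplete, eroding anti selectivity at C6. The fallback sets out from 6 (with 8) and comes back at 16. The syn aldol (2S,3R)-3-(1,3-dioxolan-2-ylmethyl)-2-[(1S)-1-hydroxybut-2-yn-1-yl]-3-methylcyclopentan-1-one F2 is taken through the operations of steps 5 and 6. This gives (1R,2S,3R)-3-(1,3-dioxolan-2-ylmethyl)-2-[(1S)-1-hydroxybut-2-yn-1-yl]-3-methyl-1-(propan-2-yl)cyclopentan-1-ol F3 and then (1R,2S,3R)-3-(1,3-dioxolan-2-ylmethyl)-2-[(1S,2Z)-1-hydroxy-3-iodobut-2-en-1-yl]-3-methyl-1-(propan-2-yl)cyclopentan-1-ol F4. F4 is coupled with acid 15 under Mitsunobu conditions (PPh3, DIAD), which should form the C6 ester with inversion and deliver 16.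

Step 5. The basic organometallic may deprotonate the β-hydroxy ketone and trigger retro-aldol cleavage or enolisation, or reduce the ketone by β-hydride transfer, instead of adding. The fallback sets out from 11 and comes back at 12. The C6 hydroxyl is silylated (Et3SiOTf, 2,6-lutidine, CH2Cl2) to (2S,3R)-3-(1,3-dioxolan-2-ylmethyl)-3-methyl-2-{(1R)-1-[(triethylsilyl)oxy]but-2-yn-1-yl}cyclopentan-1-one F5. The less basic organocerium reagent from i-PrLi and CeCl3 (THF, −78 °C) is then added to give (1R,2S,3R)-3-(1,3-dioxolan-2-ylmethyl)-3-methyl-1-(propan-2-yl)-2-{(1R)-1-[(triethylsilyl)oxy]but-2-yn-1-yl}cyclopentan-1-ol F6. Fluoride cleavage of the silyl ether (Bu4NF, THF) then gives 12.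

Further compounds
F1 | step 9 | (3R,3aS,4S,7R,8aR)-3,7-dihydroxy-6,8a-dimethyl-3-(propan-2-yl)-1,2,3,3a,4,7,8,8a-octahydroazulen-4-yl 4-{[tert-butyl(dimethyl)silyl]oxy}benzoate | O[C@@H]1C[C@@]2(C)CC[C@@](O)(C(C)C)[C@@H]2[C@@H](OC(=O)c3ccc(O[Si](C)(C)C(C)(C)C)cc3)C=C1C
F2 | step 4 | (2S,3R)-3-(1,3-dioxolan-2-ylmethyl)-2-[(1S)-1-hydroxybut-2-yn-1-yl]-3-methylcyclopentan-1-one | O1CCOC1C[C@@]2(C)CCC(=O)[C@@H]2[C@H](O)C#CC
F3 | step 4 | (1R,2S,3R)-3-(1,3-dioxolan-2-ylmethyl)-2-[(1S)-1-hydroxybut-2-yn-1-yl]-3-methyl-1-(propan-2-yl)cyclopentan-1-ol | O1CCOC1C[C@@]2(C)CC[C@@](O)(C(C)C)[C@@H]2[C@H](O)C#CC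
F4 | step 4 | (1R,2S,3R)-3-(1,3-dioxolan-2-ylmethyl)-2-[(1S,2Z)-1-hydroxy-3-iodobut-2-en-1-yl]-3-methyl-1-(propan-2-yl)cyclopentan-1-ol | O1CCOC1C[C@@]2(C)CC[C@@](O)(C(C)C)[C@@H]2[C@H](O)/C=C(/C)I
F5 | step 5 | (2S,3R)-3-(1,3-dioxolan-2-ylmethyl)-3-methyl-2-{(1R)-1-[(triethylsilyl)oxy]but-2-yn-1-yl}cyclopentan-1-one | O1CCOC1C[C@@]2(C)CCC(=O)[C@@H]2[C@@H](O[Si](CC)(CC)CC)C#CC
F6 | step 5 | (1R,2S,3R)-3-(1,3-dioxolan-2-ylmethyl)-3-methyl-1-(propan-2-yl)-2-{(1R)-1-[(triethylsilyl)oxy]but-2-yn-1-yl}cyclopentan-1-ol | O1CCOC1C[C@@]2(C)CC[C@@](O)(C(C)C)[C@@H]2[C@@H](O[Si](CC)(CC)CC)C#CC
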